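**Retrosynthetic overview** (labdane numbering: C4 carries CH3 and the ring carboxyl, C10 the angular CH3, C8=C17 is the exocyclic olefin, C11–C16 the side chain)

1. Target ⇐ SN2 demethylation of two methyl esters ⇐ hydride reduction of a C2 ketone from the face opposite the two syn-axial methyls (C4, C10) ⇐ cis-fused bicyclic 2-oxo diester.
2. Rings A then B close in one cationic head-to-tail cascade of an acyclic geranylgeranyl-type tetraene (C4–C5 first, then C9–C10, with C8=C17 formed by terminal loss of silicon in place of the enzymatic proton loss). The trigger is a 4-oxo-2-enoate, so the C2 oxygen and the C4 carboxyl are already in place.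
3. The (10Z) olefin of the tetraene encodes the cis ring fusion; a chiral counter-anion sets the absolute configuration of C4, C5, C9 and C10 at once.
4. Tetraene ⇐ Pd α-alkenylation of the zinc enolate of methyl (E)-2-methyl-4-oxopent-2-enoate (from methyl pyruvate) with a (Z)-alkenyl iodide.
5. (Z)-Alkenyl iodide ⇐ Stork–Zhao iodo-olefination ⇐ Claisen rearrangement (sets the allylsilane olefin) ⇐ alkenyl Grignard addition to the aldehyde from ozonolysis of methyl (E)-geranate.

**Assumptions**

- The SMILES is taken literally: 5-H, 9-H, the C10 methyl, the C4 methyl and the C2 hydroxyl all lie on one face (A/B cis-fused), and the side chain and the C4 carboxyl lie on the other; CIP 2S,4R,5S,9R,10R.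
- Methyl (E)-geranate is bought as the geometrically pure E ester.
- The sense of induction of the chiral acid in step 7 cannot be predicted; the (S,S) antipode is written, and the mirror-image catalyst is used if a first run gives the antipodal ketone.

**Route**

Step 1
Reactants: 1 methyl (2E)-3,7-dimethylocta-2,6-dienoate
Product: 3 methyl (2E)-3-methyl-6-oxohex-2-enoate, via secondary ozonide 2 (not isolated)
Conditions: O3 (1.0 equiv), CH2Cl2, −78 °C; PPh3, −78 → 25 °C
Reagents that add atoms: ozone, [O-][O+]=O
Why: Ozonolysis with reductive work-up (Criegee mechanism) cleaves only the electron-rich trisubstituted 6,7-olefin, because the conjugated enoate olefin reacts far more slowly with electrophilic ozone, and the 2E geometry is untouched.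

Step 2
Reactants: 3 methyl (2E)-3-methyl-6-oxohex-2-enoate; 4 (2-bromoprop-2-en-1-yl)trimethylsilane
Product: 6 methyl (2E)-6-hydroxy-3-methyl-7-[(trimethylsilyl)methyl]octa-2,7-dienoate (racemic), via alkenylmagnesium bromide 5 (not isolated)
Conditions: 4, Mg, THF, 25 °C; then 3, THF, −78 °C; H2O
Reagents that add atoms: none
Why: Chemoselective 1,2-addition of the alkenyl Grignard reagent to the aldehyde at −78 °C (the β,β-disubstituted enoate does not react) installs the 2-(silylmethyl)allyl alcohol; the new carbinol centre is racemic and is erased in step 3.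

Step 3
Reactants: 6 methyl (2E)-6-hydroxy-3-methyl-7-[(trimethylsilyl)methyl]octa-2,7-dienoate
Product: 8 methyl (2E,6Z)-3-methyl-10-oxo-7-[(trimethylsilyl)methyl]deca-2,6-dienoate, via allyl vinyl ether 7 (not isolated)
Conditions: [Ir(cod)Cl]2 (1 mol %), Na2CO3 (0.6 equiv), vinyl acetate (3 equiv), PhMe, 100 °C; then 140 °C (sealed)
Reagents that add atoms: vinyl acetate, C=COC(C)=O
Why: Iridium-catalysed transfer vinylation followed by thermal Claisen [3,3] rearrangement through a chair transition state with the carbinol substituent equatorial gives the trisubstituted olefin with the ester-bearing chain trans to the new CH2CH2CHO arm and cis to CH2SiMe3 (6Z by CIP because of silicon), and destroys the carbinol stereocentre.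

Step 4
Reactants: 8 methyl (2E,6Z)-3-methyl-10-oxo-7-[(trimethylsilyl)methyl]deca-2,6-dienoate
Product: 9 methyl (2E,6Z,10Z)-11-iodo-3-methyl-7-[(trimethylsilyl)methyl]dodeca-2,6,10-trienoate
Conditions: EtPPh3I, n-BuLi, THF, 25 °C; I2, −78 °C; NaN(SiMe3)2, −20 °C; then 8, −78 → −20 °C
Reagents that add atoms: ethyltriphenylphosphonium iodide, CC[P+](c1ccccc1)(c1ccccc1)c1ccccc1.[I-]; iodine, II
Why: Stork–Zhao iodo-olefination: the non-stabilised α-iodo ylide reacts under kinetic control to give the (Z)-2-iodo-2-alkene (iodine cis to the chain), which fixes the olefin geometry that later encodes the cis ring fusion.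

Step 5
Reactants: 10 methyl 2-oxopropanoate; 11 1-(triphenylphosphoranylidene)propan-2-one
Product: 12 methyl (2E)-2-methyl-4-oxopent-2-enoate
Conditions: CH2Cl2, 25 °C
Reagents that add atoms: none
Why: Wittig olefination of the activated keto group of methyl pyruvate with a stabilised acyl ylide gives mainly the E enoate (ketone and ester trans), and the minor Z isomer is removed by chromatography.

Step 6
Reactants: 9 methyl (2E,6Z,10Z)-11-iodo-3-methyl-7-[(trimethylsilyl)methyl]dodeca-2,6,10-trienoate; 12 methyl (2E)-2-methyl-4-oxopent-2-enoate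
Product: 15 dimethyl (2E,6Z,10Z,14E)-3,11,15-trimethyl-13-oxo-7-[(trimethylsilyl)methyl]hexadeca-2,6,10,14-tetraenedioate, via lithium enolate 13 (not isolated), via zinc enolate 14 (not isolated)
Conditions: 12 (1.5 equiv), LiN(SiMe3)2, THF, −78 °C; ZnCl2, −78 → 0 °C; then 9, Pd2(dba)3 (2.5 mol %), P(t-Bu)3 (10 mol %), THF, 25 °C
Reagents that add atoms: none
Why: Palladium-catalysed α-alkenylation of a ketone enolate (Negishi-type coupling of the zinc enolate from kinetic deprotonation of the methyl ketone) proceeds with retention at the alkenyl carbon, so the new CH2 takes the place of iodine cis to the chain (10Z), and the weakly basic zinc enolate leaves the skipped enone unisomerised.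

Step 7
Reactants: 15 dimethyl (2E,6Z,10Z,14E)-3,11,15-trimethyl-13-oxo-7-[(trimethylsilyl)methyl]hexadeca-2,6,10,14-tetraenedioate
Product: 17 methyl (1R,4aR,5R,8aS)-5-[(3E)-5-methoxy-3-methyl-5-oxopent-3-en-1-yl]-1,4a-dimethyl-6-methylidene-3-oxodecahydronaphthalene-1-carboxylate, via trimethylsilyl enol ether 16 (not isolated)
Conditions: (S,S)-IDPi acid (confined imidodiphosphorimidate built from two 3,3′-diaryl-BINOL units, N-SO2CF3; 5 mol %), allyl-SiMe3 (10 mol %), CH2Cl2 (0.01 M), −78 → −40 °C; Et3N; then aq. citric acid, THF, 0 °C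
Reagents that add atoms: none
Why: Proposed new method: the silylated acid (formed by protodesilylation of the allylsilane additive) O-silylates the C2 ketone to a 2-silyloxyallyl cation that is attacked at C4 by C5 of the 10Z olefin, the tertiary C10 cation is captured by C9 of the allylsilane in a chair–chair array, and loss of Me3Si+ forms the exocyclic C8=C17 olefin and regenerates the silylium catalyst; antiperiplanar addition across the Z olefin gives the cis fusion (5-H syn to the C10 methyl), the E enone places CO2Me equatorial (anti to the C10 methyl) and CH3 axial at C4, the olefin geometry at C8=C9 places the side chain equatorial at C9 (anti to the C10 methyl), and the chiral counter-anion directs attack to the Si face of C4 so that 4R,5S,9R,10R are set together; the closest known reaction types are Stork–Eschenmoser cation–olefin polycyclisation terminated by an allylsilane, Lewis-acid Michael-initiated polyene cyclisation, and silylium counter-anion-directed Mukaiyama–Michael and Hosomi–Sakurai catalysis.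

Step 8
Reactants: 17 methyl (1R,4aR,5R,8aS)-5-[(3E)-5-methoxy-3-methyl-5-oxopent-3-en-1-yl]-1,4a-dimethyl-6-methylidene-3-oxodecahydronaphthalene-1-carboxylate
Product: 18 methyl (1R,3S,4aR,5R,8aS)-3-hydroxy-5-[(3E)-5-methoxy-3-methyl-5-oxopent-3-en-1-yl]-1,4a-dimethyl-6-methylidenedecahydronaphthalene-1-carboxylate
Conditions: NaBH4, MeOH/CH2Cl2, −20 → 0 °C
Reagents that add atoms: none
Why: Steric-approach-controlled hydride reduction: the face of the C2 carbonyl bearing the two syn-axial methyls (C4 and C10) is blocked, so hydride enters equatorially from the opposite face and gives the axial alcohol cis to both methyls (2S), while the esters and the enoate are inert to NaBH4 at this temperature.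

Step 9
Reactants: 18 methyl (1R,3S,4aR,5R,8aS)-3-hydroxy-5-[(3E)-5-methoxy-3-methyl-5-oxopent-3-en-1-yl]-1,4a-dimethyl-6-methylidenedecahydronaphthalene-1-carboxylate
Product: 19 (1R,3S,4aR,5R,8aS)-5-[(3E)-4-carboxy-3-methylbut-3-en-1-yl]-3-hydroxy-1,4a-dimethyl-6-methylidenedecahydronaphthalene-1-carboxylic acid
Conditions: n-PrSLi (8 equiv), HMPA, 25 °C; then 1 M HCl
Reagents that add atoms: none
Why: SN2 dealkylation of the methyl esters (thiolate attack at the methyl carbons, alkyl–oxygen cleavage) frees both acids without needing attack at the hindered C4 carbonyl and without touching the stereocentres, the exocyclic olefin or the E enoate.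

**Compound list**

1 | methyl (2E)-3,7-dimethylocta-2,6-dienoate (methyl (E)-geranate) | COC(=O)/C=C(C)/CCC=C(C)C | starting material
2 | methyl (2E)-5-(5,5-dimethyl-1,2,4-trioxolan-3-yl)-3-methylpent-2-enoate (secondary ozonide, racemic) | COC(=O)/C=C(C)/CCC1OOC(C)(C)O1 | intermediate
3 | methyl (2E)-3-methyl-6-oxohex-2-enoate | COC(=O)/C=C(C)/CCC=O | intermediate
4 | (2-bromoprop-2-en-1-yl)trimethylsilane | C=C(Br)C[Si](C)(C)C | starting material
5 | bromo[3-(trimethylsilyl)prop-1-en-2-yl]magnesium | C=C([Mg]Br)C[Si](C)(C)C | intermediate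
6 | methyl (2E)-6-hydroxy-3-methyl-7-[(trimethylsilyl)methyl]octa-2,7-dienoate (racemic at C6) | COC(=O)/C=C(C)/CCC(O)C(=C)C[Si](C)(C)C | intermediate
7 | methyl (2E)-6-(ethenyloxy)-3-methyl-7-[(trimethylsilyl)methyl]octa-2,7-dienoate (racemic at C6) | COC(=O)/C=C(C)/CCC(OC=C)C(=C)C[Si](C)(C)C | intermediate
8 | methyl (2E,6Z)-3-methyl-10-oxo-7-[(trimethylsilyl)methyl]deca-2,6-dienoate | COC(=O)/C=C(C)/CC/C=C(\C[Si](C)(C)C)CCC=O | intermediate
9 | methyl (2E,6Z,10Z)-11-iodo-3-methyl-7-[(trimethylsilyl)methyl]dodeca-2,6,10-trienoate | COC(=O)/C=C(C)/CC/C=C(\C[Si](C)(C)C)CC/C=C(\I)C | intermediate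
10 | methyl 2-oxopropanoate (methyl pyruvate) | CC(=O)C(=O)OC | starting material
11 | 1-(triphenylphosphoranylidene)propan-2-one | CC(=O)C=P(c1ccccc1)(c1ccccc1)c1ccccc1 | starting material
12 | methyl (2E)-2-methyl-4-oxopent-2-enoate | COC(=O)/C(C)=C/C(C)=O | intermediate
13 | lithium (3E)-5-methoxy-4-methyl-5-oxopenta-1,3-dien-2-olate | C=C(O[Li])/C=C(C)/C(=O)OC | intermediate
14 | chlorozinc (3E)-5-methoxy-4-methyl-5-oxopenta-1,3-dien-2-olate | C=C(O[Zn]Cl)/C=C(C)/C(=O)OC | intermediate
15 | dimethyl (2E,6Z,10Z,14E)-3,11,15-trimethyl-13-oxo-7-[(trimethylsilyl)methyl]hexadeca-2,6,10,14-tetraenedioate | COC(=O)/C=C(C)/CC/C=C(\C[Si](C)(C)C)CC/C=C(C)\CC(=O)/C=C(C)/C(=O)OC | intermediate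
16 | methyl (1S,4aR,5R,8aS)-5-[(3E)-5-methoxy-3-methyl-5-oxopent-3-en-1-yl]-1,4a-dimethyl-6-methylidene-3-[(trimethylsilyl)oxy]-1,4,4a,5,6,7,8,8a-octahydronaphthalene-1-carboxylate (same spatial arrangement as 17; the C1 descriptor changes only because of the enol ether) | C=C1CC[C@H]2[C@](C)(CC(O[Si](C)(C)C)=C[C@@]2(C)C(=O)OC)[C@@H]1CC/C(C)=C/C(=O)OC | intermediate
17 | methyl (1R,4aR,5R,8aS)-5-[(3E)-5-methoxy-3-methyl-5-oxopent-3-en-1-yl]-1,4a-dimethyl-6-methylidene-3-oxodecahydronaphthalene-1-carboxylate (cis-fused; 8a-H, 5-H, 4a-CH3 and 1-CH3 on one face) | C=C1CC[C@H]2[C@](C)(CC(=O)C[C@@]2(C)C(=O)OC)[C@@H]1CC/C(C)=C/C(=O)OC | intermediate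
18 | methyl (1R,3S,4aR,5R,8aS)-3-hydroxy-5-[(3E)-5-methoxy-3-methyl-5-oxopent-3-en-1-yl]-1,4a-dimethyl-6-methylidenedecahydronaphthalene-1-carboxylate | C=C1CC[C@H]2[C@](C)(C[C@H](O)C[C@@]2(C)C(=O)OC)[C@@H]1CC/C(C)=C/C(=O)OC | intermediate
19 | (1R,3S,4aR,5R,8aS)-5-[(3E)-4-carboxy-3-methylbut-3-en-1-yl]-3-hydroxy-1,4a-dimethyl-6-methylidenedecahydronaphthalene-1-carboxylic acid (labdane numbering 2S,4R,5S,9R,10R) | C=C1CC[C@H]2[C@](C)(C[C@H](O)C[C@@]2(C)C(=O)O)[C@@H]1CC/C(C)=C/C(=O)O | target

**Step count and risks**

Total step count: 9. Longest linear sequence: 8 steps (steps 1, 2, 3, 4, 6, 7, 8, 9); step 5 is the one-step side branch.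

The step most likely to fail is step 7. The trigger, the cis-selective capture of the C10 cation and the enantioselection are all untested on this substrate. The activated ketone can also enolise toward C1 to give a conjugated silyl dienol ether. The fallback sets out from 15 and comes back at 17: 15 is cyclised without chiral information by Me2AlCl (2.2 equiv, CH2Cl2, −78 °C) through the same chair–chair cascade to the racemic ketone, that is 17 together with the mirror-image ketone F1, and 17 is isolated by preparative chromatography on a chiral stationary phase. Absolute configuration then comes from resolution instead of catalysis.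

The second is step 6. The enolate of 12 is itself a strong Michael acceptor precursor, and the product has a doubly activated CH2 that can move the 10Z olefin into conjugation. The fallback sets out from 9 and comes back at 15, building the C2–C3 bond instead of the C1–C10 bond at the end. Negishi coupling of 9 with the Reformatsky reagent BrZnCH2CO2Me (Pd(PPh3)4, THF) gives the skipped methyl ester F2. Selective saponification (LiOH, THF/H2O, 0 °C; the conjugated β,β-disubstituted enoate is much slower) gives the carboxylic acid F3. 1-Chloro-N,N,2-trimethylprop-1-en-1-amine (CH2Cl2, 0 °C, neutral) gives the acyl chloride F4. Stille acylation with methyl (2E)-2-methyl-3-(tributylstannyl)prop-2-enoate (Pd2(dba)3, tri(2-furyl)phosphine, PhMe, 60 °C) then delivers 15.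

The third is step 3. The 2-(silylmethyl)allyl alcohol may not tolerate the iridium catalyst at 100–140 °C (1,4-elimination to a diene, or olefin migration in the vinyl ether). The fallback sets out from 6 and comes back at 8. Eschenmoser–Claisen rearrangement with N,N-dimethylacetamide dimethyl acetal (xylene, 140 °C, no metal, no acid) gives the dimethylamide F5 with the same olefin geometry. Cp2Zr(H)Cl (THF, 25 °C) then reduces the tertiary amide to aldehyde 8 without touching the methyl ester.

**Further compounds**

F1 | step 7 | methyl (1S,4aS,5S,8aR)-5-[(3E)-5-methoxy-3-methyl-5-oxopent-3-en-1-yl]-1,4a-dimethyl-6-methylidene-3-oxodecahydronaphthalene-1-carboxylate (mirror image of 17) | C=C1CC[C@@H]2[C@@](C)(CC(=O)C[C@]2(C)C(=O)OC)[C@H]1CC/C(C)=C/C(=O)OC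
F2 | step 6 | dimethyl (3Z,7Z,11E)-3,11-dimethyl-7-[(trimethylsilyl)methyl]trideca-3,7,11-trienedioate | COC(=O)/C=C(C)/CC/C=C(\C[Si](C)(C)C)CC/C=C(C)\CC(=O)OC
F3 | step 6 | (3Z,7Z,11E)-13-methoxy-3,11-dimethyl-13-oxo-7-[(trimethylsilyl)methyl]trideca-3,7,11-trienoic acid | COC(=O)/C=C(C)/CC/C=C(\C[Si](C)(C)C)CC/C=C(C)\CC(=O)O
F4 | step 6 | methyl (2E,6Z,10Z)-13-chloro-3,11-dimethyl-13-oxo-7-[(trimethylsilyl)methyl]trideca-2,6,10-trienoate | COC(=O)/C=C(C)/CC/C=C(\C[Si](C)(C)C)CC/C=C(C)\CC(=O)Cl
F5 | step 3 | methyl (2E,6Z)-10-(dimethylamino)-3-methyl-10-oxo-7-[(trimethylsilyl)methyl]deca-2,6-dienoate | COC(=O)/C=C(C)/CC/C=C(\C[Si](C)(C)C)CCC(=O)N(C)C
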